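**Plan**

- Retrosynthesis: the benzyl ester and the ring A C4 methyl ether come off first. Ring A is then opened at its C1–C6 bond (aldol retron) to a 3,5,7-trioxodecanoate aryl ester. The depside C(=O)–O bond is cut to an acylketene plus the ring B phenol, the chain at C4–C5 and C6–C7 (two Claisen acylations of trimethyldioxinone), and ring B at C1–CO2H back to olivetol.
- Enabling feature: ring A carries the ester carbon on C1, OH on C2, oxygen on C4 and propyl on C6. This is the pattern left when C2 of a 3,5,7-trioxodecanoate adds to its C7 ketone, so chain C1 can already be the depside ester carbon and chain C2–C7 become ring A.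
- Forward: ring B is bought as the arene (olivetol) and dressed by carboxylation, benzyl ester formation, C4 allylation, C2 methylation and deallylation. The chain is built on the dioxinone and joined to the ring B phenol through the acylketene. Ring A is closed last, on the finished ester.
- Stereochemistry: the target has no stereocentre; the two that appear in the aldol intermediate are erased on aromatisation.
- Finish: methylation of the unchelated ring A hydroxyl, then hydrogenolysis of the benzyl ester.

Key step: step 10

Numbering used below: chain positions are those of the trioxodecanoate (C1 = ester carbon); ring positions are those of the benzoate (C1 bears the carboxyl carbon).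

**Route**

Step 1
Reactants: 1 olivetol (5-pentylbenzene-1,3-diol)
Product: 2 olivetolic acid (2,4-dihydroxy-6-pentylbenzoic acid)
Conditions: MeOMgOCO2Me (2 M in DMF, excess), 120 °C; then ice-cold 2 M aq. HCl
Reagents that add atoms: methoxymagnesium methyl carbonate MeOMgOCO2Me, COC(=O)O[Mg]OC
Why: Kolbe–Schmitt-type carboxylation in which the magnesium phenoxide chelate delivers CO2 to a ring carbon ortho to a hydroxyl, an established entry from 5-alkylresorcinols to 2,4-dihydroxy-6-alkylbenzoic acids, with the chelated magnesium salicylate shielded from decarboxylation until the cold acidic work-up.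

Step 2
Reactants: 2 olivetolic acid
Product: 3 benzyl 2,4-dihydroxy-6-pentylbenzoate
Conditions: BnBr (1.05 equiv), KHCO3, DMF, rt
Reagents that add atoms: benzyl bromide, BrCc1ccccc1
Why: SN2 O-alkylation of the carboxylate, since hydrogencarbonate ionises only the carboxylic acid and leaves both phenols protonated.

Step 3
Reactants: 3 benzyl 2,4-dihydroxy-6-pentylbenzoate
Product: 4 benzyl 4-(allyloxy)-2-hydroxy-6-pentylbenzoate
Conditions: allyl bromide (1.05 equiv), K2CO3, acetone, reflux
Reagents that add atoms: allyl bromide, C=CCBr
Why: Williamson etherification that should be selective for the C4 hydroxyl, because the C2 hydroxyl is held in a hydrogen bond to the ester carbonyl and is the poorer nucleophile.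

Step 4
Reactants: 4 benzyl 4-(allyloxy)-2-hydroxy-6-pentylbenzoate
Product: 5 benzyl 4-(allyloxy)-2-methoxy-6-pentylbenzoate
Conditions: MeI (excess), K2CO3, DMF, 50 °C
Reagents that add atoms: iodomethane, CI
Why: Williamson methylation of the remaining chelated phenol, which yields under the more forcing conditions of excess iodomethane in warm DMF while the allyl ether and benzyl ester are inert.

Step 5
Reactants: 5 benzyl 4-(allyloxy)-2-methoxy-6-pentylbenzoate
Product: 6 benzyl 4-hydroxy-2-methoxy-6-pentylbenzoate
Conditions: Pd(PPh3)4 (5 mol%), morpholine, THF, rt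
Reagents that add atoms: none
Why: Tsuji–Trost deallylation, in which zerovalent palladium ionises the allyl aryl ether to a π-allyl complex that morpholine intercepts, leaving the benzyl ester and the methyl ether untouched.

Step 6
Reactants: 7 butanoyl chloride
Product: 8 N-methoxy-N-methylbutanamide
Conditions: MeNH(OMe)·HCl, Et3N (2.2 equiv), CH2Cl2, 0 °C to rt
Reagents that add atoms: N,O-dimethylhydroxylamine hydrochloride, CNOC.Cl
Why: Schotten–Baumann-type N-acylation of the hydroxylamine by the acid chloride, the standard preparation of a Weinreb amide.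

Step 7
Reactants: 9 2,2,6-trimethyl-4H-1,3-dioxin-4-one
Product: 10 2,2-dimethyl-6-(2-oxopropyl)-4H-1,3-dioxin-4-one
Conditions: LiN(SiMe3)2 (1.05 equiv), THF, −78 °C; then AcCl (0.55 equiv), −78 °C; aq. NH4Cl
Reagents that add atoms: acetyl chloride, CC(Cl)=O
Why: vinylogous Claisen acylation of the lithium dienolate at its exocyclic γ-carbon (chain C4–C5 bond), run with half an equivalent of acetyl chloride because the more acidic product consumes a second equivalent of dienolate, which returns 9 on work-up.

Step 8
Reactants: 10 2,2-dimethyl-6-(2-oxopropyl)-4H-1,3-dioxin-4-one; 8 N-methoxy-N-methylbutanamide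
Product: 11 6-(2,4-dioxoheptyl)-2,2-dimethyl-4H-1,3-dioxin-4-one
Conditions: LiN(iPr)2 (2.2 equiv), THF, −78 °C; then 8, −78 to −20 °C; aq. NH4Cl
Reagents that add atoms: none
Why: dianion Claisen condensation in which the more basic terminal methyl carbanion attacks the Weinreb amide (chain C6–C7 bond) and the chelated tetrahedral adduct prevents over-addition until the quench.

Step 9
Reactants: 11 6-(2,4-dioxoheptyl)-2,2-dimethyl-4H-1,3-dioxin-4-one; 6 benzyl 4-hydroxy-2-methoxy-6-pentylbenzoate
Product: 13 benzyl 2-methoxy-6-pentyl-4-[(3,5,7-trioxodecanoyl)oxy]benzoate, via acylketene 12 (not isolated)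
Conditions: toluene (concentrated, 11 in slight excess), 110 °C; evaporate, use crude
Reagents that add atoms: none
Why: retro-hetero-Diels–Alder fragmentation of the dioxinone releases acetone and an acylketene, and addition of the phenol O–H across the ketene, as in the known preparation of aryl acetoacetates from dioxinones, should give the aryl β-keto ester with the depside C–O bond in place.

Step 10
Reactants: 13 benzyl 2-methoxy-6-pentyl-4-[(3,5,7-trioxodecanoyl)oxy]benzoate
Product: 15 benzyl 4-[(2,4-dihydroxy-6-propylbenzoyl)oxy]-2-methoxy-6-pentylbenzoate, via cyclic aldol adduct 14 (not isolated)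
Conditions: Et3N (2 equiv), CH2Cl2, 0 °C to rt; then HCl (4 M in 1,4-dioxane), rt
Reagents that add atoms: none
Why: Et3N generates the enolate at C2, the methylene flanked by the aryl ester and the C3 ketone, and this adds to the C7 ketone to form the ring A C1–C6 bond; loss of water from aldol 14 and enolisation of the C3 and C5 carbonyls then give the arene, the acid completing the dehydration. The closest known reaction is the biomimetic aldol aromatisation of dioxinone-derived 3,5,7-triketo esters to resorcylates. Ring A closes in a 6-(enolendo)-exo-trig mode. No stereocentre survives, the two created in 14 being erased on aromatisation. The step needs the C2-to-C7 aldol to win over pathways that expel the ring B aryloxide (attack of the C5 enol oxygen or of C6 on the ester carbon, or E1cB reversion to the ketene). This should be secured by the ketone being the better acceptor for a reversible enolate addition that aromatisation then makes irreversible, and by a weak amine in an aprotic solvent at low temperature with no alcohol or hydroxide present, where an unsolvated aryloxide is a poor leaving group.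

Step 11
Reactants: 15 benzyl 4-[(2,4-dihydroxy-6-propylbenzoyl)oxy]-2-methoxy-6-pentylbenzoate
Product: 16 benzyl 4-[(2-hydroxy-4-methoxy-6-propylbenzoyl)oxy]-2-methoxy-6-pentylbenzoate
Conditions: MeI (1.1 equiv), K2CO3 (1.1 equiv), acetone, rt
Reagents that add atoms: iodomethane, CI
Why: Williamson methylation that should be selective for the ring A C4 hydroxyl, the more acidic and unchelated one, while the C2 hydroxyl stays hydrogen-bonded to the depside carbonyl and the hindered 2,6-disubstituted aryl ester resists the mild base.

Step 12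
Reactants: 16 benzyl 4-[(2-hydroxy-4-methoxy-6-propylbenzoyl)oxy]-2-methoxy-6-pentylbenzoate
Product: 17 4-[(2-hydroxy-4-methoxy-6-propylbenzoyl)oxy]-2-methoxy-6-pentylbenzoic acid
Conditions: H2 (1 atm), 10% Pd/C, EtOAc, rt
Reagents that add atoms: none
Why: catalytic hydrogenolysis of the benzylic C–O bond frees the carboxylic acid under neutral conditions that leave the depside aryl ester, the methyl ethers and the phenol intact.

**Compound list**

1 | olivetol (5-pentylbenzene-1,3-diol) | CCCCCc1cc(O)cc(O)c1 | starting material
2 | olivetolic acid (2,4-dihydroxy-6-pentylbenzoic acid) | CCCCCc1cc(O)cc(O)c1C(=O)O | intermediate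
3 | benzyl 2,4-dihydroxy-6-pentylbenzoate | CCCCCc1cc(O)cc(O)c1C(=O)OCc1ccccc1 | intermediate
4 | benzyl 4-(allyloxy)-2-hydroxy-6-pentylbenzoate | CCCCCc1cc(OCC=C)cc(O)c1C(=O)OCc1ccccc1 | intermediate
5 | benzyl 4-(allyloxy)-2-methoxy-6-pentylbenzoate | CCCCCc1cc(OCC=C)cc(OC)c1C(=O)OCc1ccccc1 | intermediate
6 | benzyl 4-hydroxy-2-methoxy-6-pentylbenzoate | CCCCCc1cc(O)cc(OC)c1C(=O)OCc1ccccc1 | intermediate
7 | butanoyl chloride | CCCC(Cl)=O | starting material
8 | N-methoxy-N-methylbutanamide | CCCC(=O)N(C)OC | intermediate
9 | 2,2,6-trimethyl-4H-1,3-dioxin-4-one | CC1=CC(=O)OC(C)(C)O1 | starting material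
10 | 2,2-dimethyl-6-(2-oxopropyl)-4H-1,3-dioxin-4-one | CC(=O)CC1=CC(=O)OC(C)(C)O1 | intermediate
11 | 6-(2,4-dioxoheptyl)-2,2-dimethyl-4H-1,3-dioxin-4-one | CCCC(=O)CC(=O)CC1=CC(=O)OC(C)(C)O1 | intermediate
12 | acylketene dec-1-ene-1,3,5,7-tetrone | CCCC(=O)CC(=O)CC(=O)C=C=O | intermediate (not isolated)
13 | benzyl 2-methoxy-6-pentyl-4-[(3,5,7-trioxodecanoyl)oxy]benzoate | CCCC(=O)CC(=O)CC(=O)CC(=O)Oc1cc(CCCCC)c(C(=O)OCc2ccccc2)c(OC)c1 | intermediate
14 | benzyl 4-[(2-hydroxy-4,6-dioxo-2-propylcyclohexane-1-carbonyl)oxy]-2-methoxy-6-pentylbenzoate (cyclic aldol adduct, mixture of stereoisomers) | CCCC1(O)CC(=O)CC(=O)C1C(=O)Oc1cc(CCCCC)c(C(=O)OCc2ccccc2)c(OC)c1 | intermediate (not isolated)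
15 | benzyl 4-[(2,4-dihydroxy-6-propylbenzoyl)oxy]-2-methoxy-6-pentylbenzoate | CCCc1cc(O)cc(O)c1C(=O)Oc1cc(CCCCC)c(C(=O)OCc2ccccc2)c(OC)c1 | intermediate
16 | benzyl 4-[(2-hydroxy-4-methoxy-6-propylbenzoyl)oxy]-2-methoxy-6-pentylbenzoate | CCCc1cc(OC)cc(O)c1C(=O)Oc1cc(CCCCC)c(C(=O)OCc2ccccc2)c(OC)c1 | intermediate
17 | 4-[(2-hydroxy-4-methoxy-6-propylbenzoyl)oxy]-2-methoxy-6-pentylbenzoic acid | CCCCCc1cc(OC(=O)c2c(O)cc(OC)cc2CCC)cc(OC)c1C(=O)O | target

**Step count and risks**

Total step count: 12. Longest linear sequence: 9 steps (steps 1–5 and 9–12, from olivetol 1).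

Steps most likely to fail:

1. Step 10. The ring B aryloxide may be expelled before the aldol occurs: by attack of the C5 enol oxygen on the ester carbon (pyrone formation), by C6-to-C1 Claisen closure, or by E1cB reversion to the ketene. The fallback aromatises ring A before the ester bond exists; it sets out from 11 and 6 and comes back at 16. Compound 11 is folded on itself with Et3N in CH2Cl2, the dioxinone C5 adding to the terminal ketone, to give 7-hydroxy-2,2-dimethyl-5-propyl-4H-1,3-benzodioxin-4-one F1. Methylation with MeI and K2CO3 in acetone gives 7-methoxy-2,2-dimethyl-5-propyl-4H-1,3-benzodioxin-4-one F2. The sodium phenoxide of 6 (NaH, THF then DMF, 60 °C) is then added to the lactone carbonyl of F2; the opened acetonide should collapse with loss of acetone, as in the known alkoxide opening of benzodioxinones, and acidification should deliver 16.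

2. Step 9. The acylketene may be captured internally by its own C5 enol oxygen, or may dimerise, faster than the electron-poor phenol adds. The fallback traps the ketene with an alcohol and makes the depside bond by classical esterification; it sets out from 11 and comes back at 16. Heating 11 with benzyl alcohol in toluene at 110 °C gives benzyl 3,5,7-trioxodecanoate F3. Et3N in CH2Cl2 followed by HCl aromatises it to benzyl 2,4-dihydroxy-6-propylbenzoate F4. MeI and K2CO3 in acetone give benzyl 2-hydroxy-4-methoxy-6-propylbenzoate F5, and hydrogenolysis over Pd/C gives 2-hydroxy-4-methoxy-6-propylbenzoic acid F6. Condensation of F6 with phenol 6 through the mixed anhydride formed with (CF3CO)2O in toluene at rt should give 16.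

3. Step 1. Carboxylation may occur at the carbon between the two hydroxyls, conversion may stall, or the acid may decarboxylate during work-up. The fallback installs the carboxyl carbon as an aldehyde; it sets out from 1 and comes back at 5. Vilsmeier–Haack formylation (POCl3, DMF, then aq. NaOAc) gives 2,4-dihydroxy-6-pentylbenzaldehyde F7. Allyl bromide and K2CO3 in acetone give 4-(allyloxy)-2-hydroxy-6-pentylbenzaldehyde F8, and MeI and K2CO3 in DMF give 4-(allyloxy)-2-methoxy-6-pentylbenzaldehyde F9. Pinnick oxidation (NaClO2, NaH2PO4, 2-methyl-2-butene, t-BuOH/H2O) gives 4-(allyloxy)-2-methoxy-6-pentylbenzoic acid F10, which BnBr and KHCO3 in DMF convert into 5.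

**Further compounds**

F1 | step 10 | 7-hydroxy-2,2-dimethyl-5-propyl-4H-1,3-benzodioxin-4-one | CCCc1cc(O)cc2c1C(=O)OC(C)(C)O2
F2 | step 10 | 7-methoxy-2,2-dimethyl-5-propyl-4H-1,3-benzodioxin-4-one | CCCc1cc(OC)cc2c1C(=O)OC(C)(C)O2
F3 | step 9 | benzyl 3,5,7-trioxodecanoate | CCCC(=O)CC(=O)CC(=O)CC(=O)OCc1ccccc1
F4 | step 9 | benzyl 2,4-dihydroxy-6-propylbenzoate | CCCc1cc(O)cc(O)c1C(=O)OCc1ccccc1
F5 | step 9 | benzyl 2-hydroxy-4-methoxy-6-propylbenzoate | CCCc1cc(OC)cc(O)c1C(=O)OCc1ccccc1
F6 | step 9 | 2-hydroxy-4-methoxy-6-propylbenzoic acid | CCCc1cc(OC)cc(O)c1C(=O)O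
F7 | step 1 | 2,4-dihydroxy-6-pentylbenzaldehyde | CCCCCc1cc(O)cc(O)c1C=O
F8 | step 1 | 4-(allyloxy)-2-hydroxy-6-pentylbenzaldehyde | CCCCCc1cc(OCC=C)cc(O)c1C=O
F9 | step 1 | 4-(allyloxy)-2-methoxy-6-pentylbenzaldehyde | CCCCCc1cc(OCC=C)cc(OC)c1C=O
F10 | step 1 | 4-(allyloxy)-2-methoxy-6-pentylbenzoic acid | CCCCCc1cc(OCC=C)cc(OC)c1C(=O)O
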